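**Plan**

1. Retrosynthesis of 1-(4-hydroxyphenyl)octadecan-5-one (C24H40O2, achiral): the phenol O–H is first masked as O–CH3; then the C5–C6 bond (ketone carbon to the methylene on the tridecyl side) is cut after a carboxyl group is put back on C6.
2. This gives two plain carboxylic acids: 5-(4-methoxyphenyl)pentanoic acid (its carboxyl carbon becomes C5) and tetradecanoic acid (its α-carbon becomes C6; its own carboxyl is the activating group and leaves again as CO2).
3. Enabling feature: the C5 carbonyl next to the unbranched C6H2 of the tridecyl chain is the trace of a head-to-head Claisen condensation of two fatty acyl units followed by decarboxylation of the 2-alkyl-3-oxo acid, the presumed biosynthetic origin of such mid-chain ketones. The para-disubstituted benzene ring sits four methylenes from C5 and stays a spectator.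
4. Forward: the C11 aryl acid is activated as its chloride; C-acylation of the dilithium enediolate of tetradecanoic acid and decarboxylation in the same flask join the two chains into the full skeleton; O-demethylation ends the route.
5. Stereochemistry: the target has no stereocentre and no double-bond geometry. The single stereocentre met on the way (C2 of the β-keto acid) is racemic and vanishes with the CO2.

Key step: step 2

Remark: 5-(4-methoxyphenyl)pentanoic acid and tetradecanoic acid are taken as commercial materials.

**Route**

Step 1
Reactants: 1 5-(4-methoxyphenyl)pentanoic acid
Product: 2 5-(4-methoxyphenyl)pentanoyl chloride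
Conditions: (COCl)2 (1.3 equiv), DMF (cat.), CH2Cl2, 0 °C → rt; evaporate, strip twice with toluene
Reagents that add atoms: oxalyl chloride, ClC(=O)C(=O)Cl
Why: Catalytic DMF and oxalyl chloride form a chloroiminium (Vilsmeier-type) reagent that should convert the acid into the acyl chloride with loss of CO, CO2 and HCl, the aryl methyl ether being inert without a Lewis acid (acyl chloride formation).

Step 2
Reactants: 2 5-(4-methoxyphenyl)pentanoyl chloride, 3 tetradecanoic acid (myristic acid)
Product: 6 1-(4-methoxyphenyl)octadecan-5-one, via dilithium enediolate 4 (not isolated), via beta-keto acid 5 (not isolated)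
Conditions: 3 (2.2 equiv), LiN(iPr)2 (4.3 equiv), THF–DMPU, 0 → 40 °C; then 2 (1.0 equiv) in THF, −78 °C → rt; 2 M HCl; toluene, 80 °C (−CO2)
Reagents that add atoms: none
Why: Double deprotonation of 3 by LiN(iPr)2 should give the dilithium enediolate 4, whose α-carbon (the future C6) attacks the carbonyl carbon of 2 (the future C5) by addition–elimination with loss of chloride; the resulting 2-dodecyl-3-oxo carboxylate is deprotonated by the second equivalent of 4 to an inert dianion, which blocks over-acylation and aldol addition, and after acidification the free β-keto acid 5 loses CO2 on warming through a six-membered cyclic transition state to the enol of 6. The closest known reaction type is the crossed Claisen-type C-acylation of a carboxylic acid dianion with an acyl chloride followed by β-keto acid decarboxylation, which here copies the head-to-head condensation of two fatty acyl units and the spontaneous decarboxylation of the 2-alkyl-3-oxo acid presumed for the biosynthesis. No ring is closed. The one new stereocentre, C2 of 5, forms without control as a racemate and is erased when decarboxylation turns it into the C6 methylene. The step needs a fixed assignment of donor and acceptor roles and C- over O- or N-acylation: only 3 is enolised before mixing, 2 is added cold to an excess of 4 with LiN(iPr)2 kept just below two equivalents per acid, and the lithium enediolate reacts at carbon, while the anisole ring and its benzylic CH2, four carbons from the reacting centre, are too weakly acidic to interfere.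

Step 3
Reactants: 6 1-(4-methoxyphenyl)octadecan-5-one
Product: 7 1-(4-hydroxyphenyl)octadecan-5-one
Conditions: BBr3 (2.5 equiv), CH2Cl2, −78 → 0 °C; then H2O, 0 °C
Reagents that add atoms: none
Why: BBr3 complexes the aryl ether oxygen and bromide attacks the methyl group (Lewis-acid-mediated aryl methyl ether cleavage), hydrolysis of the aryloxyborane on work-up should release the phenol, and the saturated ketone is only complexed at low temperature and returned unchanged.

**Compound list**

1 | 5-(4-methoxyphenyl)pentanoic acid | COc1ccc(CCCCC(=O)O)cc1 | starting material
2 | 5-(4-methoxyphenyl)pentanoyl chloride | COc1ccc(CCCCC(=O)Cl)cc1 | intermediate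
3 | tetradecanoic acid (myristic acid) | CCCCCCCCCCCCCC(=O)O | starting material
4 | dilithium tetradec-1-ene-1,1-diolate (enediolate of 3) | CCCCCCCCCCCCC=C([O-])[O-].[Li+].[Li+] | intermediate (not isolated)
5 | 2-dodecyl-7-(4-methoxyphenyl)-3-oxoheptanoic acid (racemic) | CCCCCCCCCCCCC(C(=O)O)C(=O)CCCCc1ccc(OC)cc1 | intermediate (not isolated)
6 | 1-(4-methoxyphenyl)octadecan-5-one | CCCCCCCCCCCCCC(=O)CCCCc1ccc(OC)cc1 | intermediate
7 | 1-(4-hydroxyphenyl)octadecan-5-one | CCCCCCCCCCCCCC(=O)CCCCc1ccc(O)cc1 | target

**Summary**

Total step count: 3. Longest linear sequence: 3 steps (1 → 2 → 6 → 7).

**Steps most likely to fail**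

Step 2. C-acylation may lose out to proton transfer from the α-CH2 of the acyl chloride (ketene formation), to O-acylation of the enediolate or to N-acylation of the liberated diisopropylamine. The long-chain dilithium enediolate may also aggregate and react sluggishly. The fallback sets out from 2. Schotten–Baumann acylation of MeNHOMe·HCl with K2CO3 in CH2Cl2/H2O should give N-methoxy-N-methyl-5-(4-methoxyphenyl)pentanamide F1. Tridecylmagnesium bromide F2, prepared from commercial 1-bromotridecane (CCCCCCCCCCCCCBr) and Mg turnings in THF, is then added to F1 at 0 °C. The chelated tetrahedral magnesium adduct should resist a second addition and release the ketone on aqueous NH4Cl work-up (Weinreb ketone synthesis). The fallback comes back to the route at 6.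

Step 3. Lewis-acid-promoted enolisation of the ketone with aldol self-condensation, or incomplete ether cleavage because the carbonyl ties up the boron reagent, may erode the last step. The fallback sets out from 6. Ketalisation with ethylene glycol and TsOH in toluene under Dean–Stark water removal should give 2-[4-(4-methoxyphenyl)butyl]-2-tridecyl-1,3-dioxolane F3. SN2 demethylation with NaSEt in DMF at 130 °C, to which the ketal is inert, should give 4-[4-(2-tridecyl-1,3-dioxolan-2-yl)butyl]phenol F4. Hydrolysis of the ketal with 1 M HCl in THF then comes back to the route at 7.

Step 1. Hydrolysis of the acyl chloride during isolation, or carry-over of HCl and oxalyl chloride that would quench the enediolate in step 2, may undermine the activation. The fallback sets out from 1. Treatment with 1H-benzotriazole and SOCl2 in CH2Cl2 at rt should give the bench-stable, chromatographable 1-[5-(4-methoxyphenyl)pentanoyl]-1H-benzotriazole F5. F5 is added in place of 2 to the enediolate 4 under the conditions of step 2 (C-acylation, then acidification and thermal decarboxylation through 5). The fallback comes back to the route at 6.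

**Further compounds**

F1 | step 2 | N-methoxy-N-methyl-5-(4-methoxyphenyl)pentanamide | COc1ccc(CCCCC(=O)N(C)OC)cc1
F2 | step 2 | tridecylmagnesium bromide | CCCCCCCCCCCCC[Mg]Br
F3 | step 3 | 2-[4-(4-methoxyphenyl)butyl]-2-tridecyl-1,3-dioxolane | CCCCCCCCCCCCCC1(CCCCc2ccc(OC)cc2)OCCO1
F4 | step 3 | 4-[4-(2-tridecyl-1,3-dioxolan-2-yl)butyl]phenol | CCCCCCCCCCCCCC1(CCCCc2ccc(O)cc2)OCCO1
F5 | step 1 | 1-[5-(4-methoxyphenyl)pentanoyl]-1H-benzotriazole | COc1ccc(CCCCC(=O)n2nnc3ccccc32)cc1
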